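**Strategy.** The ten-membered carbocycle is not closed directly: it is revealed by contracting a thirteen-membered cyclic ether in which O6 bridges C6 and C13. Tin–lithium exchange at C6 starts a [2,3]-Wittig shift that forms C6–C7, sets both stereocentres, frees O6 for the ester and creates the exocyclic C11=C13 methylene of the later lactone ring on C7/C8. The step exploits the C6 carbinol next to C7, which carries the C11(=C13)–C12 unit, i.e. a homoallylic alcohol inscribed in ring C1–C10. Its precursor is an α-stannyl bis-allylic ether with a D-threitol-derived C8/C9 acetonide, silyl ethers at O2 and O12, and three geometry-defined trisubstituted olefins.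

Key step: step 21

Remarks on the chemistry (assumptions and design choices):
- Locants: ring C1–C10 (C1=C10 bearing C14H3, C4 bearing C15H3); C11, C12, C13 are the three-carbon unit on C7.
- Commercial (−)-2,3-O-isopropylidene-D-threitol (1) is taken as the D-tartrate-derived C7–C10 unit; its (4R,5R) centres become C8 (R) and C9 (R).
- The stannyl carbon C6 of 26–28 forms as both epimers and is written without a descriptor; the delocalised lithio species is assumed not to keep that configuration.
- O12 carries a triisopropylsilyl group, because a small trialkylsilyl group could move to the O6 alkoxide after the shift.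
- The Z C4=C5 bond is made inside a six-membered lactone, so its geometry cannot be wrong.

**Step 1**
Reactants: 1 (−)-2,3-O-isopropylidene-D-threitol
Product: 2 mono-(4-methoxybenzyl) ether of 1 (ether carbon = C7, free carbinol carbon = C10)
Conditions: NaH (1.0 equiv), 4-MeOC6H4CH2Cl, Bu4NI (cat.), THF–DMF, 0 °C → rt
Reagents that add atoms: 4-methoxybenzyl chloride, COc1ccc(CCl)cc1
Why: Williamson etherification of the monosodium alkoxide; the diol is C2-symmetric, so either hydroxyl gives the same mono-ether and no stereocentre is touched.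

**Step 2**
Reactants: 2 mono-PMB ether
Product: 3 (4S,5R)-5-{[(4-methoxybenzyl)oxy]methyl}-2,2-dimethyl-1,3-dioxolane-4-carbaldehyde (C10 aldehyde)
Conditions: TEMPO (cat.), PhI(OAc)2, CH2Cl2, rt
Reagents that add atoms: none
Why: Oxoammonium (TEMPO) oxidation of the primary alcohol stops at the aldehyde under non-basic conditions, so the α-alkoxy centre C9 is not epimerised.

**Step 3**
Reactants: 3 C10 aldehyde
Product: 4 (4R,5R)-4-ethynyl-5-{[(4-methoxybenzyl)oxy]methyl}-2,2-dimethyl-1,3-dioxolane (C10≡C1 alkyne)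
Conditions: dimethyl (1-diazo-2-oxopropyl)phosphonate, K2CO3, MeOH, 0 °C → rt
Reagents that add atoms: dimethyl (1-diazo-2-oxopropyl)phosphonate, CC(=O)C(=[N+]=[N-])P(=O)(OC)OC
Why: Ohira–Bestmann (Seyferth–Gilbert) homologation converts the aldehyde into the terminal alkyne under mild carbonate conditions, and the trans-dioxolane is the favoured epimer, so C9 is safe.

**Step 4**
Reactants: 4 alkyne
Product: 6 methyl 3-[(4R,5R)-5-{[(4-methoxybenzyl)oxy]methyl}-2,2-dimethyl-1,3-dioxolan-4-yl]prop-2-ynoate, via lithium acetylide 5 (not isolated)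
Conditions: n-BuLi, THF, −78 °C; then ClCO2Me, −78 → 0 °C
Reagents that add atoms: methyl chloroformate, COC(=O)Cl
Why: Deprotonation of the terminal alkyne and C-acylation of the lithium acetylide by the chloroformate gives the ynoate, whose ester carbon is C2.

**Step 5**
Reactants: 6 ynoate
Product: 7 methyl (2Z)-3-[(4R,5R)-5-{[(4-methoxybenzyl)oxy]methyl}-2,2-dimethyl-1,3-dioxolan-4-yl]but-2-enoate
Conditions: Me2CuLi (MeLi, CuI), THF, −78 °C; MeOH then aq. NH4Cl at −78 °C
Reagents that add atoms: lithium dimethylcuprate, [Li+].C[Cu-]C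
Why: Conjugate syn-carbocupration of the ynoate and cold protonation of the vinylcopper place CH3 and H cis, i.e. C9 cis to C2, which fixes the Z C1=C10 geometry.

**Step 6**
Reactants: 7 (Z)-enoate
Product: 8 (2Z)-3-[(4R,5R)-5-{[(4-methoxybenzyl)oxy]methyl}-2,2-dimethyl-1,3-dioxolan-4-yl]but-2-en-1-ol
Conditions: i-Bu2AlH (2.2 equiv), CH2Cl2, −78 °C
Reagents that add atoms: none
Why: 1,2-Reduction of the enoate by the aluminium hydride gives the allylic alcohol without touching the trisubstituted olefin.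

**Step 7**
Reactants: 8 allylic alcohol
Product: 9 (2Z)-3-[(4R,5R)-5-{[(4-methoxybenzyl)oxy]methyl}-2,2-dimethyl-1,3-dioxolan-4-yl]but-2-enal (C2 aldehyde)
Conditions: MnO2, CH2Cl2, rt
Reagents that add atoms: none
Why: Allylic oxidation with MnO2 is neutral and selective for the allylic alcohol, so the Z-enal should form without isomerisation.

**Step 8**
Reactants: 9 (Z)-enal
Product: 10 (2Z,4S)-2-[(4R,5R)-5-{[(4-methoxybenzyl)oxy]methyl}-2,2-dimethyl-1,3-dioxolan-4-yl]-6-methylhepta-2,6-dien-4-ol (C2 carbinol, S)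
Conditions: (−)-Ipc2BOMe (from (+)-α-pinene), CH2=C(CH3)CH2MgCl, Et2O, −78 °C → rt; then 9, −78 °C; NaOH, H2O2
Reagents that add atoms: methallylmagnesium chloride, CC(=C)C[Mg]Cl
Why: Brown allylboration, in which the methallylborane derived from (+)-α-pinene adds to the Si face of the enal through a chair transition state under reagent control, setting C2 as S.

**Step 9**
Reactants: 10 homoallylic alcohol
Product: 11 (2Z,4S)-2-[(4R,5R)-5-{[(4-methoxybenzyl)oxy]methyl}-2,2-dimethyl-1,3-dioxolan-4-yl]-6-methylhepta-2,6-dien-4-yl prop-2-enoate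
Conditions: CH2=CHCOCl, i-Pr2NEt, CH2Cl2, −78 → 0 °C
Reagents that add atoms: acryloyl chloride, C=CC(=O)Cl
Why: O-Acylation of the secondary allylic alcohol with the acid chloride installs C5 and C6 as an acrylate.

**Step 10**
Reactants: 11 acrylate
Product: 12 (6S)-6-{(1Z)-2-[(4R,5R)-5-{[(4-methoxybenzyl)oxy]methyl}-2,2-dimethyl-1,3-dioxolan-4-yl]prop-1-en-1-yl}-4-methyl-5,6-dihydro-2H-pyran-2-one
Conditions: second-generation Grubbs catalyst (5 mol %), CH2Cl2 (5 mM), 40 °C
Reagents that add atoms: none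
Why: Ring-closing metathesis between the acrylate and the 1,1-disubstituted olefin closes the six-membered lactone, whose ring forces C3 and C6 cis (Z C4=C5), while the trisubstituted C1=C10 olefin is too hindered to compete.

**Step 11**
Reactants: 12 unsaturated lactone
Product: 13 (2Z,5S,6Z)-7-[(4R,5R)-5-{[(4-methoxybenzyl)oxy]methyl}-2,2-dimethyl-1,3-dioxolan-4-yl]-3-methylocta-2,6-diene-1,5-diol (C6–OH and C2–OH)
Conditions: i-Bu2AlH (4 equiv), CH2Cl2, −78 → 0 °C
Reagents that add atoms: none
Why: Exhaustive hydride reduction of the unsaturated lactone through its lactol opens it to the 1,5-diol with the Z olefin geometry retained.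

**Step 12**
Reactants: 13 diol
Product: 15 bis-silyl ether of 13 (O6 as SiEt3 ether, O2 as SiMe2t-Bu ether), via mono-triethylsilyl ether 14 (not isolated)
Conditions: Et3SiCl (1.05 equiv), 2,6-lutidine, CH2Cl2, −78 °C; then t-BuMe2SiOTf, −78 → 0 °C
Reagents that add atoms: chlorotriethylsilane, CC[Si](Cl)(CC)CC; tert-butyldimethylsilyl triflate, CC(C)(C)[Si](C)(C)OS(=O)(=O)C(F)(F)F
Why: Silylation under kinetic control, the primary allylic hydroxyl taking the chlorosilane at −78 °C and the remaining secondary hydroxyl then being capped by the more reactive silyl triflate.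

**Step 13**
Reactants: 15 bis-silyl ether
Product: 16 primary alcohol (15 with the PMB group removed, free C7–OH)
Conditions: DDQ, CH2Cl2–pH 7 phosphate buffer, 0 °C
Reagents that add atoms: none
Why: Oxidative cleavage of the electron-rich 4-methoxybenzyl ether by DDQ (benzylic hydride abstraction, then hydrolysis) in buffered medium should spare the silyl ethers, the acetonide and the olefins.

**Step 14**
Reactants: 16 primary alcohol
Product: 17 C7 aldehyde (dioxolane-4-carbaldehyde bearing the C10–C6 chain; C8 unchanged in space)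
Conditions: Dess–Martin periodinane, pyridine, CH2Cl2, 0 °C → rt
Reagents that add atoms: none
Why: Dess–Martin oxidation of the primary alcohol to the α-alkoxy aldehyde under buffered, non-epimerising conditions.

**Step 15**
Reactants: 18 ethyl (triphenyl-λ5-phosphanylidene)acetate
Product: 20 ethyl 3-[(triisopropylsilyl)oxy]-2-(triphenyl-λ5-phosphanylidene)propanoate, via phosphonium chloride 19 (not isolated)
Conditions: i-Pr3SiOCH2Cl, CH2Cl2, rt; then aq. NaOH
Reagents that add atoms: (triisopropylsiloxy)methyl chloride, ClCO[Si](C(C)C)(C(C)C)C(C)C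
Why: C-Alkylation of the ester-stabilised phosphorane by the reactive α-chloro ether and deprotonation of the resulting phosphonium salt give the α-substituted stabilised ylide.

**Step 16**
Reactants: 17 C7 aldehyde; 20 ylide
Product: 21 ethyl enoate (C7=C11 with C8 trans to the ester carbon C13 and cis to C12H2OSi(i-Pr)3; E)
Conditions: toluene, 80 °C
Reagents that add atoms: none
Why: Wittig olefination with an α-substituted stabilised ylide is E-selective (C8 trans to the ester), which places C12 cis to C8 as the later shift requires.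

**Step 17**
Reactants: 21 enoate
Product: 22 allylic alcohol (21 with C13 as CH2OH)
Conditions: i-Bu2AlH (2.5 equiv), CH2Cl2, −78 °C
Reagents that add atoms: none
Why: 1,2-Reduction of the enoate gives the C13 allylic alcohol, the silyl ethers and the acetonide being inert to the aluminium hydride.

**Step 18**
Reactants: 22 allylic alcohol
Product: 24 allylic chloride (22 with C13 as CH2Cl), via allylic mesylate 23 (not isolated)
Conditions: MsCl, 2,4,6-collidine, LiCl, DMF, 0 °C
Reagents that add atoms: lithium chloride, [Li+].[Cl-]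
Why: In situ mesylation and SN2 displacement by chloride at the primary centre give the allylic chloride without allylic transposition.

**Step 19**
Reactants: 24 allylic chloride
Product: 25 seco chloro enal (24 with C6 as aldehyde; 4Z enal)
Conditions: (COCl)2, DMSO, CH2Cl2, −78 → −30 °C; then Et3N
Reagents that add atoms: none
Why: Swern conditions cleave the primary triethylsilyl ether selectively through the alkoxysulfonium ion and oxidise it directly to the Z-enal, leaving the secondary and bulky silyl ethers and the allylic chloride.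

**Step 20**
Reactants: 25 seco chloro enal
Product: 27 13-membered cyclic α-(tributylstannyl) bis-allylic ether (O6–C13 closed; 2S,8R,9R; 4Z, 1(10)Z; C8 trans to C13 across C7=C11; both C6 epimers), via lithium α-stannyl alkoxide 26 (not isolated)
Conditions: Bu3SnLi (1.05 equiv; from Bu3SnH, LiN(i-Pr)2), THF, −78 °C; then cannula into THF–HMPA, Bu4NI (cat.), 1 mM, −78 → −10 °C
Reagents that add atoms: tributylstannyllithium, [Li][Sn](CCCC)(CCCC)CCCC
Why: Kinetic 1,2-addition of the stannyl anion to the enal at −78 °C (faster than attack on the allylic chloride, and the β,β-disubstituted terminus blocks conjugate addition) gives the α-stannyl alkoxide, which is O-alkylated by the allylic chloride in a Williamson macro-etherification (13-exo-tet) of a chain pre-organised by three trisubstituted olefins and the trans-dioxolane.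

**Step 21**
Reactants: 27 cyclic α-stannyl ether
Product: 29 (2S,6R,7S,8R,9R)-2-(tert-butyldimethylsilyloxy)-8,9-O-isopropylidene-4,10-dimethyl-7-[3-(triisopropylsilyloxy)prop-1-en-2-yl]cyclodeca-1(10),4-dien-6-ol (both ring olefins Z), via α-alkoxy allyllithium 28 (not isolated)
Conditions: n-BuLi (1.3 equiv), THF, −78 °C; aq. NH4Cl
Reagents that add atoms: none
Why: n-BuLi attacks tin, Bu4Sn is expelled and the α-alkoxy allyllithium 28 forms only at C6; it rearranges suprafacially through a five-membered envelope transition state in which C6 bonds to C7 while O6–C13 breaks, the π bond moving to C11=C13 and O6 ending as the lithium alkoxide. The closest known reaction type is the Still–Wittig (tin–lithium exchange) variant of the [2,3]-Wittig rearrangement, used here as the ring contraction of a 13-membered diallylic ether to a cyclodecadiene. The ten-membered carbocycle closes in a formal 10-exo-trig sense (C11=C13 ends exocyclic) by a three-atom contraction driven by alkoxide formation. C7 (S) is controlled by C8: allylic 1,3-strain with the cis CH2OSi(i-Pr)3 group holds C8–H in the olefin plane and the carbanion should add anti to the C8–O8 bond. C6 (R) follows from the C7=C11 geometry (C8 trans to C13) with C5 exo on the envelope, which gives the anti C6/C7 relation, and both C6 epimers of 27 should converge because the delocalised lithio species does not keep the stannane configuration. The step needs the [2,3] shift over [1,2] and [1,4] shifts and retention of the Z C4=C5 bond, which the low temperature, the short life of the anion and the fully substituted C4 terminus should secure, while the bulky silyl group on O12 cannot migrate to the new alkoxide.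

**Step 22**
Reactants: 29 cyclodecadienol; 30 (R)-2-methylbutanoic acid
Product: 31 6-O-[(2R)-2-methylbutanoyl] ester of 29
Conditions: DCC, DMAP (cat.), CH2Cl2, 0 °C → rt
Reagents that add atoms: none
Why: Steglich esterification of the only free hydroxyl (O6) with a non-activated α-branched acid, whose stereocentre is not prone to epimerisation under these conditions.

**Step 23**
Reactants: 31 ester
Product: 32 tetraol (31 without both silyl groups and the acetonide; free OH at C2, C8, C9, C12)
Conditions: HF (48 % aq.), MeCN, 0 °C → rt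
Reagents that add atoms: none
Why: Aqueous HF cleaves both silyl ethers and hydrolyses the strained trans-fused acetonide in one operation at an acidity too low to ionise the allylic ester or alcohols.

**Step 24**
Reactants: 32 tetraol
Product: 35 CNP0176600.1 (target), via hydroxy enal 33 (not isolated), via lactol 34 (not isolated)
Conditions: TEMPO (0.2 equiv), PhI(OAc)2 (2.5 equiv), CH2Cl2, rt
Reagents that add atoms: none
Why: Oxoammonium oxidation is selective for the primary allylic hydroxyl at C12, the aldehyde is trapped by O8 as the five-membered lactol and this is oxidised on to the α-methylene γ-lactone (oxidative lactonisation), the hindered secondary hydroxyls at C2 and C9 reacting far more slowly.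

**Compound list**

1 | (−)-2,3-O-isopropylidene-D-threitol, [(4R,5R)-2,2-dimethyl-1,3-dioxolane-4,5-diyl]dimethanol | OC[C@H]1OC(C)(C)O[C@@H]1CO | starting material
2 | [(4R,5R)-5-{[(4-methoxybenzyl)oxy]methyl}-2,2-dimethyl-1,3-dioxolan-4-yl]methanol | OC[C@H]1OC(C)(C)O[C@@H]1COCc1ccc(OC)cc1 | intermediate
3 | (4S,5R)-5-{[(4-methoxybenzyl)oxy]methyl}-2,2-dimethyl-1,3-dioxolane-4-carbaldehyde | O=C[C@H]1OC(C)(C)O[C@@H]1COCc1ccc(OC)cc1 | intermediate
4 | (4R,5R)-4-ethynyl-5-{[(4-methoxybenzyl)oxy]methyl}-2,2-dimethyl-1,3-dioxolane | C#C[C@H]1OC(C)(C)O[C@@H]1COCc1ccc(OC)cc1 | intermediate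
5 | lithium acetylide of 4 | [Li]C#C[C@H]1OC(C)(C)O[C@@H]1COCc1ccc(OC)cc1 | intermediate (not isolated)
6 | methyl 3-[(4R,5R)-5-{[(4-methoxybenzyl)oxy]methyl}-2,2-dimethyl-1,3-dioxolan-4-yl]prop-2-ynoate | COC(=O)C#C[C@H]1OC(C)(C)O[C@@H]1COCc1ccc(OC)cc1 | intermediate
7 | methyl (2Z)-3-[(4R,5R)-5-{[(4-methoxybenzyl)oxy]methyl}-2,2-dimethyl-1,3-dioxolan-4-yl]but-2-enoate | COC(=O)/C=C(/C)[C@H]1OC(C)(C)O[C@@H]1COCc1ccc(OC)cc1 | intermediate
8 | (2Z)-3-[(4R,5R)-5-{[(4-methoxybenzyl)oxy]methyl}-2,2-dimethyl-1,3-dioxolan-4-yl]but-2-en-1-ol | OC/C=C(/C)[C@H]1OC(C)(C)O[C@@H]1COCc1ccc(OC)cc1 | intermediate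
9 | (2Z)-3-[(4R,5R)-5-{[(4-methoxybenzyl)oxy]methyl}-2,2-dimethyl-1,3-dioxolan-4-yl]but-2-enal | O=C/C=C(/C)[C@H]1OC(C)(C)O[C@@H]1COCc1ccc(OC)cc1 | intermediate
10 | (2Z,4S)-2-[(4R,5R)-5-{[(4-methoxybenzyl)oxy]methyl}-2,2-dimethyl-1,3-dioxolan-4-yl]-6-methylhepta-2,6-dien-4-ol | C=C(C)C[C@H](O)/C=C(/C)[C@H]1OC(C)(C)O[C@@H]1COCc1ccc(OC)cc1 | intermediate
11 | (2Z,4S)-2-[(4R,5R)-5-{[(4-methoxybenzyl)oxy]methyl}-2,2-dimethyl-1,3-dioxolan-4-yl]-6-methylhepta-2,6-dien-4-yl prop-2-enoate | C=CC(=O)O[C@@H](CC(C)=C)/C=C(/C)[C@H]1OC(C)(C)O[C@@H]1COCc1ccc(OC)cc1 | intermediate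
12 | (6S)-6-{(1Z)-2-[(4R,5R)-5-{[(4-methoxybenzyl)oxy]methyl}-2,2-dimethyl-1,3-dioxolan-4-yl]prop-1-en-1-yl}-4-methyl-5,6-dihydro-2H-pyran-2-one | CC1=CC(=O)O[C@@H](C1)/C=C(/C)[C@H]2OC(C)(C)O[C@@H]2COCc3ccc(OC)cc3 | intermediate
13 | (2Z,5S,6Z)-7-[(4R,5R)-5-{[(4-methoxybenzyl)oxy]methyl}-2,2-dimethyl-1,3-dioxolan-4-yl]-3-methylocta-2,6-diene-1,5-diol | OC/C=C(/C)C[C@H](O)/C=C(/C)[C@H]1OC(C)(C)O[C@@H]1COCc1ccc(OC)cc1 | intermediate
14 | 1-O-triethylsilyl ether of 13 (O6 silylated, C2–OH free) | CC[Si](CC)(CC)OC/C=C(/C)C[C@H](O)/C=C(/C)[C@H]1OC(C)(C)O[C@@H]1COCc1ccc(OC)cc1 | intermediate (not isolated)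
15 | bis-silyl ether of 13: O6–SiEt3, (2S)-O2–SiMe2t-Bu, C7–OPMB, trans-acetonide as in 1 | CC[Si](CC)(CC)OC/C=C(/C)C[C@H](O[Si](C)(C)C(C)(C)C)/C=C(/C)[C@H]1OC(C)(C)O[C@@H]1COCc1ccc(OC)cc1 | intermediate
16 | primary alcohol: 15 with free C7–OH | CC[Si](CC)(CC)OC/C=C(/C)C[C@H](O[Si](C)(C)C(C)(C)C)/C=C(/C)[C@H]1OC(C)(C)O[C@@H]1CO | intermediate
17 | C7 aldehyde from 16 (C8 and C9 unchanged in space) | CC[Si](CC)(CC)OC/C=C(/C)C[C@H](O[Si](C)(C)C(C)(C)C)/C=C(/C)[C@H]1OC(C)(C)O[C@@H]1C=O | intermediate
18 | ethyl (triphenyl-λ5-phosphanylidene)acetate | CCOC(=O)C=P(c1ccccc1)(c1ccccc1)c1ccccc1 | starting material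
19 | {1-ethoxy-1-oxo-3-[(triisopropylsilyl)oxy]propan-2-yl}triphenylphosphonium chloride | CCOC(=O)C(CO[Si](C(C)C)(C(C)C)C(C)C)[P+](c1ccccc1)(c1ccccc1)c1ccccc1.[Cl-] | intermediate (not isolated)
20 | ethyl 3-[(triisopropylsilyl)oxy]-2-(triphenyl-λ5-phosphanylidene)propanoate | CCOC(=O)C(CO[Si](C(C)C)(C(C)C)C(C)C)=P(c1ccccc1)(c1ccccc1)c1ccccc1 | intermediate
21 | ethyl enoate: 17 extended at C7 to C7=C11(C12H2OSi(i-Pr)3)–C13O2Et, C8 trans to C13 (E) | CC[Si](CC)(CC)OC/C=C(/C)C[C@H](O[Si](C)(C)C(C)(C)C)/C=C(/C)[C@H]1OC(C)(C)O[C@@H]1/C=C(\CO[Si](C(C)C)(C(C)C)C(C)C)C(=O)OCC | intermediate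
22 | allylic alcohol: 21 with C13 as CH2OH | CC[Si](CC)(CC)OC/C=C(/C)C[C@H](O[Si](C)(C)C(C)(C)C)/C=C(/C)[C@H]1OC(C)(C)O[C@@H]1/C=C(\CO[Si](C(C)C)(C(C)C)C(C)C)CO | intermediate
23 | C13 methanesulfonate of 22 | CC[Si](CC)(CC)OC/C=C(/C)C[C@H](O[Si](C)(C)C(C)(C)C)/C=C(/C)[C@H]1OC(C)(C)O[C@@H]1/C=C(\CO[Si](C(C)C)(C(C)C)C(C)C)COS(C)(=O)=O | intermediate (not isolated)
24 | allylic chloride: 22 with C13 as CH2Cl | CC[Si](CC)(CC)OC/C=C(/C)C[C@H](O[Si](C)(C)C(C)(C)C)/C=C(/C)[C@H]1OC(C)(C)O[C@@H]1/C=C(\CO[Si](C(C)C)(C(C)C)C(C)C)CCl | intermediate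
25 | seco chloro enal: 24 with C6 as aldehyde (4Z) | O=C/C=C(/C)C[C@H](O[Si](C)(C)C(C)(C)C)/C=C(/C)[C@H]1OC(C)(C)O[C@@H]1/C=C(\CO[Si](C(C)C)(C(C)C)C(C)C)CCl | intermediate
26 | lithium alkoxide of the C6 α-(tributylstannyl) carbinol from 25 (both C6 epimers) | [Li]OC([Sn](CCCC)(CCCC)CCCC)/C=C(/C)C[C@H](O[Si](C)(C)C(C)(C)C)/C=C(/C)[C@H]1OC(C)(C)O[C@@H]1/C=C(\CO[Si](C(C)C)(C(C)C)C(C)C)CCl | intermediate (not isolated)
27 | 13-membered cyclic α-(tributylstannyl) bis-allylic ether, O6 linked to C13; 2S,8R,9R; 4Z, 1(10)Z; C8 trans to C13; both C6 epimers | C1/C(C)=C\C([Sn](CCCC)(CCCC)CCCC)OC/C(CO[Si](C(C)C)(C(C)C)C(C)C)=C/[C@H]2OC(C)(C)O[C@@H]2/C(C)=C\[C@H]1O[Si](C)(C)C(C)(C)C | intermediate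
28 | C6-lithio derivative of 27 (α-alkoxy allyllithium) | C1/C(C)=C\C([Li])OC/C(CO[Si](C(C)C)(C(C)C)C(C)C)=C/[C@H]2OC(C)(C)O[C@@H]2/C(C)=C\[C@H]1O[Si](C)(C)C(C)(C)C | intermediate (not isolated)
29 | (2S,6R,7S,8R,9R)-2-(tert-butyldimethylsilyloxy)-8,9-O-isopropylidene-4,10-dimethyl-7-[3-(triisopropylsilyloxy)prop-1-en-2-yl]cyclodeca-1(10),4-dien-6-ol (both ring olefins Z) | C1/C(C)=C\[C@@H](O)[C@H](C(=C)CO[Si](C(C)C)(C(C)C)C(C)C)[C@H]2OC(C)(C)O[C@@H]2/C(C)=C\[C@H]1O[Si](C)(C)C(C)(C)C | intermediate
30 | (R)-2-methylbutanoic acid | CC[C@@H](C)C(=O)O | starting material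
31 | 6-O-[(2R)-2-methylbutanoyl] ester of 29 | C1/C(C)=C\[C@@H](OC(=O)[C@H](C)CC)[C@H](C(=C)CO[Si](C(C)C)(C(C)C)C(C)C)[C@H]2OC(C)(C)O[C@@H]2/C(C)=C\[C@H]1O[Si](C)(C)C(C)(C)C | intermediate
32 | tetraol: 31 with free OH at C2, C8, C9 and C12 (stereocentres unchanged in space) | C1/C(C)=C\[C@@H](OC(=O)[C@H](C)CC)[C@H](C(=C)CO)[C@@H](O)[C@H](O)/C(C)=C\[C@H]1O | intermediate
33 | C12 aldehyde of 32 | C1/C(C)=C\[C@@H](OC(=O)[C@H](C)CC)[C@H](C(=C)C=O)[C@@H](O)[C@H](O)/C(C)=C\[C@H]1O | intermediate (not isolated)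
34 | 8,12-lactol (O8 closed onto C12, lactol carbon undefined) | C=C1C(O)O[C@@H]2[C@@H]1[C@H](OC(=O)[C@H](C)CC)/C=C(/C)C[C@H](O)/C=C(/C)[C@H]2O | intermediate (not isolated)
35 | CNP0176600.1: (2S,6R,7S,8R,9R)-8,12-olide with 6-O-(2R)-2-methylbutanoate, 2-OH, 9-OH, 11(13)-methylene, both ring olefins Z | C=C1C(=O)O[C@@H]2[C@@H]1[C@H](OC(=O)[C@H](C)CC)/C=C(/C)C[C@H](O)/C=C(/C)[C@H]2O | target

**Step count and risks**

Total step count: 24. Longest linear sequence: 23 steps (1 → 35; step 15 is the side branch).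

Steps most likely to fail:

1. Step 21 (key step). The shift may proceed with poor facial selectivity at C7 or with loss of the anti C6/C7 relation; a [1,2]-shift may compete; the allyl anion may lose the Z C4=C5 geometry. Fallback, known chemistry with the polarity reversed (C7 nucleophile, C6 electrophile): it sets out from 24. The chloride is displaced by Bu3SnLi (THF, −78 °C) to give the C13 allylstannane F2. Swern unmasking as in step 19 gives the stannyl aldehyde F3. BF3·OEt2 (CH2Cl2, −78 °C, high dilution) then effects the intramolecular allylstannane–aldehyde addition (SE2′ at C7) through an open transition state, closing the ten-membered ring. The fallback comes back to the route at 29.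

2. Step 20. The α-stannyl alkoxide may revert to enal and stannyl anion, or re-add in conjugate fashion, before the slow thirteen-membered O-alkylation takes place; the stannyl anion may also attack the allylic chloride. Fallback, known chemistry that needs no stannane: it sets out from 25. Chromium dichloride (CrCl2, excess; LiI cat.; THF–DMF, high dilution, rt) inserts divalent chromium into the allylic chloride to give the allylchromium dichloride F1 (not isolated). F1 adds through its γ-carbon C7 to the C6 aldehyde in a chair transition state, which should be anti-selective (intramolecular Nozaki–Hiyama–Kishi allylation). The fallback comes back to the route at 29.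

3. Step 24. The secondary allylic hydroxyls at C2 and C9 may be over-oxidised, or the lactol may close onto O9 and give the six-membered lactone. Fallback that separates oxidation from lactonisation: it sets out from 31. HF·pyridine (pyridine–THF) removes both silyl groups but not the acetonide and gives the diol F4. TEMPO/PhI(OAc)2 oxidises only the primary allylic alcohol to the enal F5. Pinnick oxidation (NaClO2, NaH2PO4, 2-methyl-2-butene) gives the acid F6. Aqueous acetic acid (40 °C) then hydrolyses the acetonide, and the liberated O8 closes the thermodynamically preferred five-membered lactone. The fallback comes back to the route at 35.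

**Further compounds**

F1 | step 20 | allylchromium dichloride from 25 (C13–CrCl2, trivalent chromium; not isolated) | O=C/C=C(/C)C[C@H](O[Si](C)(C)C(C)(C)C)/C=C(/C)[C@H]1OC(C)(C)O[C@@H]1/C=C(\CO[Si](C(C)C)(C(C)C)C(C)C)C[Cr](Cl)Cl
F2 | step 21 | C13 allylstannane: 24 with CH2SnBu3 in place of CH2Cl | CC[Si](CC)(CC)OC/C=C(/C)C[C@H](O[Si](C)(C)C(C)(C)C)/C=C(/C)[C@H]1OC(C)(C)O[C@@H]1/C=C(\CO[Si](C(C)C)(C(C)C)C(C)C)C[Sn](CCCC)(CCCC)CCCC
F3 | step 21 | stannyl aldehyde: F2 with C6 as aldehyde | O=C/C=C(/C)C[C@H](O[Si](C)(C)C(C)(C)C)/C=C(/C)[C@H]1OC(C)(C)O[C@@H]1/C=C(\CO[Si](C(C)C)(C(C)C)C(C)C)C[Sn](CCCC)(CCCC)CCCC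
F4 | step 24 | diol: 31 with free C2–OH and C12–OH, acetonide kept | C1/C(C)=C\[C@@H](OC(=O)[C@H](C)CC)[C@H](C(=C)CO)[C@H]2OC(C)(C)O[C@@H]2/C(C)=C\[C@H]1O
F5 | step 24 | C12 aldehyde of F4 | C1/C(C)=C\[C@@H](OC(=O)[C@H](C)CC)[C@H](C(=C)C=O)[C@H]2OC(C)(C)O[C@@H]2/C(C)=C\[C@H]1O
F6 | step 24 | C12 carboxylic acid of F4 | C1/C(C)=C\[C@@H](OC(=O)[C@H](C)CC)[C@H](C(=C)C(=O)O)[C@H]2OC(C)(C)O[C@@H]2/C(C)=C\[C@H]1O
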